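**Retrosynthetic overview**

1. The γ-lactone (O1–C2) is closed last: C8a–OH adds to a C2 aldehyde that already carries the C3 methylene, and MnO2 oxidises this lactol and the C1′ carbinol (giving the crotonyl ketone) in one operation.
2. C5–OH comes from a C5 ketone by hydride delivery from the C7 hydroxyl. C7–OH and C8–O come from a β-epoxide of a C7=C8 allylic alcohol, opened by water at tertiary C7 with inversion. The C1′ chain comes from the C7 ester (CH2OH, CHO, propenyl addition).
3. The seven-membered ring comes from a formal (4+3) cycloaddition: a rhodium vinylcarbenoid from an (E)-4-silyloxy vinyldiazoacetate cyclopropanates C5=C6 of a (2Z,4E)-2-silyloxydiene (bonds C6–C7 and C5–C7), and the cis-divinylcyclopropane undergoes Cope rearrangement (bond C3a–C8a).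
4. Feature used: in the cyclohepta[b]furan-2-one core (O1, C2, C3, C3a, C4–C8, C8a) the carbocycle carries C8a–O, C3a–C3 and C6–CH3 on one face, next to an acyl-bearing quaternary C7, with oxygen at C5 and a CH2 at C4. This is the pattern of a 1,4-cycloheptadiene (C4=C5 enol ether, C7=C8 enoate) formed through a boat Cope transition state.
5. Ring order: carbocycle first (step 5), lactone last (steps 17–18). The diene comes from an HWE reaction and enol silylation; the diazo ester comes from a diazoacetate aldol addition and dehydration.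

Key step: step 5

**Conventions and assumptions**

- Ring atoms keep the target numbering throughout. C1′ is the carbon attached to C7. The α face is the face carrying C8a–O, C3a–C3 and C6–CH3; β is the opposite face.
- Assumption on the sense of induction: Rh2(R-DOSP)4 is taken to attack the enol ether with the same facial sense as in its styrene cyclopropanations, which gives the series drawn; if the opposite sense is found, Rh2(S-DOSP)4 is used.
- The carbenoid oxygen is carried as a TBS ether and the ester as ethyl, because (tert-butyldimethylsilyloxy)acetaldehyde and ethyl diazoacetate are catalogue compounds. The side-chain ether is p-methoxybenzyl so that it can be cleaved oxidatively in the presence of alkenes.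
- The E enol ether of the diazo ester is made by elimination next to the diazo carbon, because soft enolisation of an aldehyde would favour the Z enol ether, which would place C8a–O on the wrong face.
- Compounds 15–28 are mixtures of epimers at C1′ (26–27 also of C2 anomers, 23 of C3 epimers); these centres disappear by step 18.

**Route**

Step 1
Reactants: 1 3-[(4-methoxybenzyl)oxy]propanal; 2 diethyl (2-oxobutyl)phosphonate
Product: 3 (E)-7-[(4-methoxybenzyl)oxy]hept-4-en-3-one
Conditions: LiCl, i-Pr2NEt, MeCN, rt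
Reagents that add atoms: none
Why: Horner–Wadsworth–Emmons olefination under mild amine/lithium chloride conditions should give the E enone without β-elimination of the β-alkoxy aldehyde.

Step 2
Reactants: 3 (E)-7-[(4-methoxybenzyl)oxy]hept-4-en-3-one
Product: 4 (2Z,4E)-3-(tert-butyldimethylsilyloxy)-7-[(4-methoxybenzyl)oxy]hepta-2,4-diene
Conditions: TBSOTf, Et3N, CH2Cl2, 0 °C
Reagents that add atoms: tert-butyldimethylsilyl triflate, CC(C)(C)[Si](C)(C)OS(=O)(=O)C(F)(F)F
Why: Soft enolisation (silyl triflate/amine enol silylation) of the ethyl vinyl ketone at the α′ position should give the cross-conjugated 2-silyloxydiene as the Z enol ether (methyl cis to OSi, trans to the vinyl group), as is usual for ethyl ketones.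

Step 3
Reactants: 5 ethyl diazoacetate; 6 (tert-butyldimethylsilyloxy)acetaldehyde
Product: 7 ethyl 4-(tert-butyldimethylsilyloxy)-2-diazo-3-hydroxybutanoate (racemic)
Conditions: DBU (10 mol %), MeCN, rt
Reagents that add atoms: none
Why: Base-catalysed aldol-type addition of the acidic diazoacetate C–H to the aldehyde; the racemic carbinol centre is destroyed in step 4.

Step 4
Reactants: 7 ethyl 4-(tert-butyldimethylsilyloxy)-2-diazo-3-hydroxybutanoate
Product: 9 ethyl (E)-4-(tert-butyldimethylsilyloxy)-2-diazobut-3-enoate, via dichlorophosphate 8 (not isolated)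
Conditions: POCl3, Et3N, CH2Cl2, 0 °C → rt
Reagents that add atoms: none
Why: Dehydration of a β-hydroxy-α-diazo ester through its dichlorophosphate is an established route to vinyldiazoacetates, and because C3=C4 forms next to the planar, fully substituted diazo carbon, allylic 1,3-strain should enforce the E enol ether.

Step 5
Reactants: 4 (2Z,4E)-silyloxydiene (2 equiv); 9 ethyl (E)-4-(tert-butyldimethylsilyloxy)-2-diazobut-3-enoate
Product: 11 ethyl (3R,4R,7R)-3,6-bis(tert-butyldimethylsilyloxy)-4-{2-[(4-methoxybenzyl)oxy]ethyl}-7-methylcyclohepta-1,5-diene-1-carboxylate, via cis-divinylcyclopropane 10 (not isolated)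
Conditions: Rh2(R-DOSP)4 (1 mol %), hexanes, −78 °C → rt (9 added slowly), then 40 °C
Reagents that add atoms: none
Why: The divalent rhodium prolinate dimer decomposes 9 to a donor/acceptor vinylcarbenoid that cyclopropanates the electron-rich Z enol ether C5=C6 of 4 (attack at nucleophilic C6, charge at C5 stabilised by oxygen and the vinyl group), forming C6–C7 and C5–C7 with the two alkenyl groups cis; the closest known reaction is the enantioselective vinylcarbenoid–diene formal (4+3) cycloaddition by tandem cyclopropanation and Cope rearrangement. The seven-membered ring then closes by a [3,3] sigmatropic shift of 10 through a boat transition state, which forms C3a–C8a and breaks C5–C7. C3a and C8a are set by the two E alkenes, whose substituents sit exo in the boat and so end up cis to each other. C6 is set by the Z enol ether geometry, which places the methyl group trans to both alkenyl groups on the cyclopropane and therefore on the same face as the C3a and C8a substituents. Absolute configuration comes from the chiral prolinate ligands of the catalyst. The step needs reaction at the trisubstituted enol ether and not at the E-disubstituted alkene (E alkenes are poor partners and the enol ether is far more nucleophilic), cyclopropanation faster than C–H insertion at the benzylic ether (excess diene, low temperature, hydrocarbon solvent), and Cope rearrangement faster than heterolysis of the donor–acceptor cyclopropane (cis-divinyl arrangement, non-polar medium).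

Step 6
Reactants: 11 cycloheptadiene ethyl ester
Product: 12 C7 hydroxymethyl cycloheptadiene (allylic alcohol)
Conditions: i-Bu2AlH, CH2Cl2, −78 °C; aq. potassium sodium tartrate
Reagents that add atoms: none
Why: 1,2-Reduction of the conjugated ester by the aluminium hydride gives the primary allylic alcohol, and the neutral work-up keeps the silyl enol ether; no stereocentre is touched.

Step 7
Reactants: 12 allylic alcohol
Product: 13 β-epoxy alcohol (C7–C8 epoxide)
Conditions: Ti(OiPr)4 (10 mol %), L-(+)-diisopropyl tartrate (12 mol %), t-BuOOH, 4 Å molecular sieves, CH2Cl2, −20 °C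
Reagents that add atoms: tert-butyl hydroperoxide, CC(C)(C)OO
Why: Sharpless epoxidation acts only on the allylic alcohol and spares the silyl enol ether; the L-(+)-tartrate and the substrate (C6–CH3 and C8a–OTBS shield the α face) both direct oxygen to the β face of C7=C8, setting C7 and C8.

Step 8
Reactants: 13 β-epoxy alcohol
Product: 14 β-epoxy aldehyde
Conditions: SO3·pyridine, DMSO, i-Pr2NEt, CH2Cl2, 0 °C
Reagents that add atoms: none
Why: Parikh–Doering oxidation of the primary alcohol under basic, non-acidic conditions tolerates the epoxide and silyl enol ether, and the quaternary α-carbon cannot epimerise.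

Step 9
Reactants: 14 β-epoxy aldehyde
Product: 15 epoxy carbinol with (E)-propenyl group on C1′ (both C1′ epimers)
Conditions: (E)-1-bromopropene, t-BuLi (2 equiv), Et2O, −78 °C; then 14, THF, −78 °C; aq. NH4Cl
Reagents that add atoms: (E)-1-bromoprop-1-ene, C/C=C/Br (used as (E)-prop-1-enyllithium, C/C=C/[Li])
Why: 1,2-Addition of the alkenyllithium, formed with retention of geometry by bromine–lithium exchange, to the aldehyde; the new C1′ centre is not controlled because it becomes the ketone carbon in step 18.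

Step 10
Reactants: 15 epoxy carbinol
Product: 16 C1′ tert-butyldimethylsilyl ether
Conditions: TBSOTf, 2,6-lutidine, CH2Cl2, −78 °C
Reagents that add atoms: tert-butyldimethylsilyl triflate, CC(C)(C)[Si](C)(C)OS(=O)(=O)C(F)(F)F
Why: Silylation of the hindered secondary alcohol, so that it can neither steer the later hydride delivery nor be acylated; no stereocentre changes.

Step 11
Reactants: 16 epoxy silyl enol ether
Product: 18 C5 ketone with C7–OH α and C8–OH β, via epoxy ketone 17 (not isolated)
Conditions: HClO4 (0.1 M aq.), THF, 0 °C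
Reagents that add atoms: water, O
Why: Dilute acid hydrolyses the silyl enol ether to the C5 ketone (protonation at C4) and opens the trisubstituted epoxide by acid-catalysed hydrolysis in the Markovnikov sense, water attacking tertiary C7 from the α face with inversion so that C7–OH is α while C8–OH stays β.

Step 12
Reactants: 18 keto diol
Product: 19 C8 isobutyrate
Conditions: i-PrCOCl, pyridine, DMAP (cat.), CH2Cl2, 0 °C → rt
Reagents that add atoms: isobutyryl chloride, CC(C)C(=O)Cl
Why: DMAP-catalysed acylation takes the secondary C8 hydroxyl and not the tertiary C7 hydroxyl (a C5/C8 hemiketal form of 18 would react through the open hydroxy ketone), with retention at C8.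

Step 13
Reactants: 19 β-hydroxy ketone
Product: 20 5,7-anti diol (C5–OH β)
Conditions: Me4NBH(OAc)3, AcOH/MeCN, −30 → 0 °C
Reagents that add atoms: none
Why: Evans–Saksena reduction: the only free hydroxyl (tertiary C7–OH, α face) binds boron and delivers hydride intramolecularly to the α face of the C5 ketone, giving the anti 1,3-diol with C5–OH β.

Step 14
Reactants: 20 p-methoxybenzyl ether
Product: 21 primary alcohol (C3a–CH2CH2OH)
Conditions: DDQ, CH2Cl2/pH 7 buffer, 0 °C
Reagents that add atoms: none
Why: Oxidative cleavage of the p-methoxybenzyl ether (hydride abstraction, then hydrolysis of the oxocarbenium ion) leaves the alkene, ester and silyl ethers intact.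

Step 15
Reactants: 21 primary alcohol
Product: 22 aldehyde (C3a–CH2CHO)
Conditions: TEMPO (10 mol %), PhI(OAc)2, CH2Cl2, rt
Reagents that add atoms: none
Why: Oxoammonium-mediated oxidation selects the primary alcohol over the secondary C5 and tertiary C7 hydroxyls, and with C8a–O still silylated the aldehyde cannot close to a lactol and over-oxidise.

Step 16
Reactants: 22 aldehyde
Product: 24 α-methylene aldehyde (C3=CH2), via Mannich base 23 (not isolated)
Conditions: CH2=NMe2+ I− (Eschenmoser salt), Et3N, CH2Cl2, rt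
Reagents that add atoms: N,N-dimethylmethyleneiminium iodide, C=[N+](C)C.[I-]
Why: Mannich reaction of the aldehyde at C3 followed by β-elimination of dimethylamine installs the methylene under conditions mild enough for the isobutyrate and free hydroxyls; C3a is not enolised.

Step 17
Reactants: 24 α-methylene aldehyde
Product: 26 α-methylene lactol, via hydroxy enal 25 (not isolated)
Conditions: HF·pyridine, pyridine, THF, 0 °C → rt
Reagents that add atoms: none
Why: Acidic fluoride removes both secondary silyl ethers without base-induced acyl migration, and the freed C8a hydroxyl adds to the cis-disposed aldehyde (hemiacetal formation) to give the cis-fused lactol.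

Step 18
Reactants: 26 α-methylene lactol
Product: 29 (3aS,5R,6S,7S,8S,8aR)-7-[(2E)-but-2-enoyl]-5,7-dihydroxy-6-methyl-3-methylidene-2-oxooctahydro-2H-cyclohepta[b]furan-8-yl 2-methylpropanoate, via keto lactol 27 (not isolated), via hydroxy lactone 28 (not isolated)
Conditions: MnO2 (activated, excess), CH2Cl2, rt
Reagents that add atoms: none
Why: Manganese dioxide oxidises only the two allylic hydroxyls, the C1′ carbinol to the (E)-crotonyl ketone and the allylic lactol to the α-methylene lactone, and leaves the saturated secondary C5–OH and tertiary C7–OH.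

**Compound list**

1 | 3-[(4-methoxybenzyl)oxy]propanal | O=CCCOCc1ccc(OC)cc1 | starting material
2 | diethyl (2-oxobutyl)phosphonate | CCC(=O)CP(=O)(OCC)OCC | starting material
3 | (E)-7-[(4-methoxybenzyl)oxy]hept-4-en-3-one | CCC(=O)/C=C/CCOCc1ccc(OC)cc1 | intermediate
4 | (2Z,4E)-3-(tert-butyldimethylsilyloxy)-7-[(4-methoxybenzyl)oxy]hepta-2,4-diene | C/C=C(O[Si](C)(C)C(C)(C)C)/C=C/CCOCc1ccc(OC)cc1 | intermediate (key-step precursor)
5 | ethyl diazoacetate | CCOC(=O)C=[N+]=[N-] | starting material
6 | (tert-butyldimethylsilyloxy)acetaldehyde | O=CCO[Si](C)(C)C(C)(C)C | starting material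
7 | ethyl 4-(tert-butyldimethylsilyloxy)-2-diazo-3-hydroxybutanoate (racemic) | CCOC(=O)C(=[N+]=[N-])C(O)CO[Si](C)(C)C(C)(C)C | intermediate
8 | ethyl 4-(tert-butyldimethylsilyloxy)-3-(dichlorophosphoryloxy)-2-diazobutanoate | CCOC(=O)C(=[N+]=[N-])C(OP(=O)(Cl)Cl)CO[Si](C)(C)C(C)(C)C | intermediate (not isolated)
9 | ethyl (E)-4-(tert-butyldimethylsilyloxy)-2-diazobut-3-enoate | CCOC(=O)C(=[N+]=[N-])/C=C/O[Si](C)(C)C(C)(C)C | intermediate (key-step precursor)
10 | ethyl 2-(tert-butyldimethylsilyloxy)-1-[(E)-2-(tert-butyldimethylsilyloxy)ethenyl]-2-[(E)-4-(4-methoxybenzyloxy)but-1-enyl]-3-methylcyclopropane-1-carboxylate; the two alkenyl groups cis, the methyl trans to both | CCOC(=O)[C@@]1(/C=C/O[Si](C)(C)C(C)(C)C)[C@@H](C)[C@]1(O[Si](C)(C)C(C)(C)C)/C=C/CCOCc2ccc(OC)cc2 | intermediate (not isolated)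
11 | ethyl (3R,4R,7R)-3,6-bis(tert-butyldimethylsilyloxy)-4-{2-[(4-methoxybenzyl)oxy]ethyl}-7-methylcyclohepta-1,5-diene-1-carboxylate (target numbering: CO2Et on C7, C7=C8, C8a–OTBS, C3a side chain, C4=C5–OTBS, C6–CH3; the three substituents all α) | CC(C)(C)[Si](C)(C)O[C@@H]1[C@H](CCOCc2ccc(OC)cc2)C=C(O[Si](C)(C)C(C)(C)C)[C@H](C)C(C(=O)OCC)=C1 | intermediate (key-step product)
12 | as 11 with CH2OH in place of CO2Et on C7 | CC(C)(C)[Si](C)(C)O[C@@H]1[C@H](CCOCc2ccc(OC)cc2)C=C(O[Si](C)(C)C(C)(C)C)[C@H](C)C(CO)=C1 | intermediate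
13 | as 12 with a C7–C8 epoxide on the β face (CH2OH on C7 pointing α) | CC(C)(C)[Si](C)(C)O[C@@H]1[C@H](CCOCc2ccc(OC)cc2)C=C(O[Si](C)(C)C(C)(C)C)[C@H](C)[C@@]3(CO)O[C@@H]13 | intermediate
14 | as 13 with CHO on C7 | CC(C)(C)[Si](C)(C)O[C@@H]1[C@H](CCOCc2ccc(OC)cc2)C=C(O[Si](C)(C)C(C)(C)C)[C@H](C)[C@@]3(C=O)O[C@@H]13 | intermediate
15 | as 13 with CH(OH)–(E)-CH=CH–CH3 on C7 (both C1′ epimers) | CC(C)(C)[Si](C)(C)O[C@@H]1[C@H](CCOCc2ccc(OC)cc2)C=C(O[Si](C)(C)C(C)(C)C)[C@H](C)[C@@]3(C(O)/C=C/C)O[C@@H]13 | intermediate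
16 | as 15 with C1′–OTBS | CC(C)(C)[Si](C)(C)O[C@@H]1[C@H](CCOCc2ccc(OC)cc2)C=C(O[Si](C)(C)C(C)(C)C)[C@H](C)[C@@]3(C(O[Si](C)(C)C(C)(C)C)/C=C/C)O[C@@H]13 | intermediate
17 | as 16 with the enol ether cleaved: C5 ketone, C4 methylene, β-epoxide kept | CC(C)(C)[Si](C)(C)O[C@@H]1[C@H](CCOCc2ccc(OC)cc2)CC(=O)[C@H](C)[C@@]3(C(O[Si](C)(C)C(C)(C)C)/C=C/C)O[C@@H]13 | intermediate (not isolated)
18 | cycloheptanone: C5 ketone, C6–CH3 α, C7–OH α with C1′(OTBS)–(E)-propenyl β, C8–OH β, C8a–OTBS α, C3a–CH2CH2OPMB α | CC(C)(C)[Si](C)(C)O[C@@H]1[C@H](CCOCc2ccc(OC)cc2)CC(=O)[C@H](C)[C@@](O)(C(O[Si](C)(C)C(C)(C)C)/C=C/C)[C@H]1O | intermediate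
19 | as 18 with C8–O-isobutyryl | CC(C)(C)[Si](C)(C)O[C@@H]1[C@H](CCOCc2ccc(OC)cc2)CC(=O)[C@H](C)[C@@](O)(C(O[Si](C)(C)C(C)(C)C)/C=C/C)[C@H]1OC(=O)C(C)C | intermediate
20 | as 19 with C5–OH β in place of the ketone | CC(C)(C)[Si](C)(C)O[C@@H]1[C@H](CCOCc2ccc(OC)cc2)C[C@@H](O)[C@H](C)[C@@](O)(C(O[Si](C)(C)C(C)(C)C)/C=C/C)[C@H]1OC(=O)C(C)C | intermediate
21 | as 20 with C3a–CH2CH2OH | CC(C)(C)[Si](C)(C)O[C@@H]1[C@H](CCO)C[C@@H](O)[C@H](C)[C@@](O)(C(O[Si](C)(C)C(C)(C)C)/C=C/C)[C@H]1OC(=O)C(C)C | intermediate
22 | as 20 with C3a–CH2CHO | CC(C)(C)[Si](C)(C)O[C@@H]1[C@H](CC=O)C[C@@H](O)[C@H](C)[C@@](O)(C(O[Si](C)(C)C(C)(C)C)/C=C/C)[C@H]1OC(=O)C(C)C | intermediate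
23 | as 22 with CH2NMe2 on the aldehyde α-carbon C3 (both epimers) | CC(C)(C)[Si](C)(C)O[C@@H]1[C@H](C(CN(C)C)C=O)C[C@@H](O)[C@H](C)[C@@](O)(C(O[Si](C)(C)C(C)(C)C)/C=C/C)[C@H]1OC(=O)C(C)C | intermediate (not isolated)
24 | as 22 with C3=CH2 (2-substituted propenal on C3a) | CC(C)(C)[Si](C)(C)O[C@@H]1[C@H](C(=C)C=O)C[C@@H](O)[C@H](C)[C@@](O)(C(O[Si](C)(C)C(C)(C)C)/C=C/C)[C@H]1OC(=O)C(C)C | intermediate
25 | as 24 with both silyl ethers removed (C8a–OH, C1′–OH), open hydroxy aldehyde form | O[C@@H]1[C@H](C(=C)C=O)C[C@@H](O)[C@H](C)[C@@](O)(C(O)/C=C/C)[C@H]1OC(=O)C(C)C | intermediate (not isolated)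
26 | lactol of the target skeleton: C2 is CH(OH) (both anomers), C1′ is CH(OH) (both epimers), ring centres as in the target | C=C1C(O)O[C@@H]2[C@H]1C[C@@H](O)[C@H](C)[C@@](O)(C(O)/C=C/C)[C@H]2OC(=O)C(C)C | intermediate
27 | as 26 with the C1′ ketone (crotonyl) and the C2 lactol | C=C1C(O)O[C@@H]2[C@H]1C[C@@H](O)[C@H](C)[C@@](O)(C(=O)/C=C/C)[C@H]2OC(=O)C(C)C | intermediate (not isolated)
28 | as 26 with the C2 lactone and the C1′ carbinol | C=C1C(=O)O[C@@H]2[C@H]1C[C@@H](O)[C@H](C)[C@@](O)(C(O)/C=C/C)[C@H]2OC(=O)C(C)C | intermediate (not isolated)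
29 | (3aS,5R,6S,7S,8S,8aR)-7-[(2E)-but-2-enoyl]-5,7-dihydroxy-6-methyl-3-methylidene-2-oxooctahydro-2H-cyclohepta[b]furan-8-yl 2-methylpropanoate (CNP0123946.1) | C=C1C(=O)O[C@@H]2[C@H]1C[C@@H](O)[C@H](C)[C@@](O)(C(=O)/C=C/C)[C@H]2OC(=O)C(C)C | target

**Step count**

Total: 18 steps. Longest linear sequence: 16 steps (steps 1, 2, 5–18; the diazo branch, steps 3, 4, 5–18, is equally long).

**Steps most likely to fail**

Step 5. Process: enantiofacial control at the carbenoid may be weak with the ethyl ester and the bulky silyloxyvinyl donor, giving material of low enantiomeric purity. Fallback: stereocontrol from an ester auxiliary with an achiral catalyst, setting out from 6 and 4 and returning at 12.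
- (R)-Pantolactone is esterified with glyoxylic acid chloride p-toluenesulfonylhydrazone (PhNMe2, then Et3N); the hydrazone ester F1 fragments in the flask to (R)-pantolactonyl diazoacetate F2.
- DBU-catalysed addition of F2 to 6 gives the β-hydroxy diazo ester F3, and POCl3/Et3N dehydrates it through dichlorophosphate F4 to the (E)-silyloxyvinyl diazo ester F5.
- Decomposition of F5 with Rh2(O2CC7H15)4 in hexanes in the presence of 4 should give, through cyclopropane F6, the pantolactonyl cycloheptadienecarboxylate F7, the facial bias now coming from the auxiliary carbonyl.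
- i-Bu2AlH then cleaves the auxiliary ester reductively and gives 12. The (S)-lactone is used if the (R)-auxiliary induces the opposite sense.

Step 11. Process: the C7–O bond may ionise ahead of water attack, allowing a 1,2-shift of hydrogen or propenyl from the silyloxy-bearing C1′ (semipinacol rearrangement), or water may attack C8 and invert the wrong centre; the secondary silyl ethers may also be partly lost. Fallback: the hydrolysis is moved to the primary epoxy alcohol and the propenyl group is brought in afterwards, setting out from 13 and returning at 19.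
- Dilute HClO4 in aqueous THF converts 13 through epoxy ketone F8 into keto triol F9 (C7–OH α, C8–OH β).
- TEMPO/PhI(OAc)2 oxidises the primary alcohol to hydroxy aldehyde F10, and i-PrCOCl/pyridine/DMAP acylates the only secondary hydroxyl to give isobutyrate aldehyde F11.
- A Nozaki–Hiyama–Kishi addition of (E)-1-iodopropene (CrCl2, NiCl2 cat., DMSO), which takes the aldehyde and spares the C5 ketone and the ester, gives carbinol F12.
- TBSOTf/2,6-lutidine at −78 °C silylates the secondary allylic hydroxyl and gives 19.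

Step 13. Process: ligand exchange at the tertiary C7 hydroxyl may be too slow, so that hydride is not delivered intramolecularly (no reaction, or unselective attack at C5). Fallback: undirected reduction and inversion, setting out from 19 and returning at 20.
- NaBH4/CeCl3·7H2O in MeOH at −40 °C reduces the ketone; any 20 formed is used directly, and the 5-epi alcohol F13 is separated.
- A Mitsunobu reaction of F13 with formic acid (PPh3, DIAD) gives the inverted β-formate F14.
- NaHCO3 in MeOH removes the formate in the presence of the isobutyrate and gives 20.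

**Further compounds**

F1 | step 5 | (R)-pantolactonyl glyoxylate p-toluenesulfonylhydrazone (not isolated) | Cc1ccc(cc1)S(=O)(=O)NN=CC(=O)O[C@H]1C(=O)OCC1(C)C
F2 | step 5 | (R)-pantolactonyl diazoacetate [(3R)-4,4-dimethyl-2-oxooxolan-3-yl diazoacetate] | [N-]=[N+]=CC(=O)O[C@H]1C(=O)OCC1(C)C
F3 | step 5 | (R)-pantolactonyl 4-(tert-butyldimethylsilyloxy)-2-diazo-3-hydroxybutanoate (carbinol epimers) | CC(C)(C)[Si](C)(C)OCC(O)C(=[N+]=[N-])C(=O)O[C@H]1C(=O)OCC1(C)C
F4 | step 5 | dichlorophosphate of F3 (not isolated) | CC(C)(C)[Si](C)(C)OCC(OP(=O)(Cl)Cl)C(=[N+]=[N-])C(=O)O[C@H]1C(=O)OCC1(C)C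
F5 | step 5 | (R)-pantolactonyl (E)-4-(tert-butyldimethylsilyloxy)-2-diazobut-3-enoate | CC(C)(C)[Si](C)(C)O/C=C/C(=[N+]=[N-])C(=O)O[C@H]1C(=O)OCC1(C)C
F6 | step 5 | pantolactonyl ester analogue of cyclopropane 10 (not isolated) | O=C(O[C@H]3C(=O)OCC3(C)C)[C@@]1(/C=C/O[Si](C)(C)C(C)(C)C)[C@@H](C)[C@]1(O[Si](C)(C)C(C)(C)C)/C=C/CCOCc2ccc(OC)cc2
F7 | step 5 | pantolactonyl ester analogue of cycloheptadiene 11 | CC(C)(C)[Si](C)(C)O[C@@H]1[C@H](CCOCc2ccc(OC)cc2)C=C(O[Si](C)(C)C(C)(C)C)[C@H](C)C(C(=O)O[C@H]3C(=O)OCC3(C)C)=C1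
F8 | step 11 | as 13 with the enol ether cleaved: C5 ketone, β-epoxide, C7–CH2OH (not isolated) | CC(C)(C)[Si](C)(C)O[C@@H]1[C@H](CCOCc2ccc(OC)cc2)CC(=O)[C@H](C)[C@@]3(CO)O[C@@H]13
F9 | step 11 | keto triol: C5 ketone, C7–OH α, C7–CH2OH β, C8–OH β | CC(C)(C)[Si](C)(C)O[C@@H]1[C@H](CCOCc2ccc(OC)cc2)CC(=O)[C@H](C)[C@@](O)(CO)[C@H]1O
F10 | step 11 | as F9 with CHO on C7 | CC(C)(C)[Si](C)(C)O[C@@H]1[C@H](CCOCc2ccc(OC)cc2)CC(=O)[C@H](C)[C@@](O)(C=O)[C@H]1O
F11 | step 11 | as F10 with C8–O-isobutyryl | CC(C)(C)[Si](C)(C)O[C@@H]1[C@H](CCOCc2ccc(OC)cc2)CC(=O)[C@H](C)[C@@](O)(C=O)[C@H]1OC(=O)C(C)C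
F12 | step 11 | as 19 with free C1′–OH (both epimers) | CC(C)(C)[Si](C)(C)O[C@@H]1[C@H](CCOCc2ccc(OC)cc2)CC(=O)[C@H](C)[C@@](O)(C(O)/C=C/C)[C@H]1OC(=O)C(C)C
F13 | step 13 | 5-epimer of 20 (C5–OH α) | CC(C)(C)[Si](C)(C)O[C@@H]1[C@H](CCOCc2ccc(OC)cc2)C[C@H](O)[C@H](C)[C@@](O)(C(O[Si](C)(C)C(C)(C)C)/C=C/C)[C@H]1OC(=O)C(C)C
F14 | step 13 | C5 β-formate of 20 | CC(C)(C)[Si](C)(C)O[C@@H]1[C@H](CCOCc2ccc(OC)cc2)C[C@@H](OC=O)[C@H](C)[C@@](O)(C(O[Si](C)(C)C(C)(C)C)/C=C/C)[C@H]1OC(=O)C(C)C
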